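**Plan**

- Numbering follows the cembrane skeleton: ring A is the 14-membered carbocycle C1–C14, ring B the butenolide (C1, C15, C16, O, C2); the oxirane sits on C7/C8 and the acetate on C13.
- Enabling feature: the ring B oxygen on C2 is allylic to the E-C3=C4(C18) bond, whose far carbon C5 is bonded to C6, and it lies cis to C16 across C1=C15. This is the 1,4-opening pattern of an isopropenyl oxirane spanning C2–C3, set beside an ester that the freed oxygen can acylate.
- Retrosynthesis: remove the acetate; reopen the C7–O oxirane bond to a 7-ketone/8-silyloxy pair so that C6 can carry a β-keto ester; cut O–C16 (ring B) and C5–C6 (ring A) together to the open-chain vinyl oxirane 28; then cut C2–C3 (sulfonium ylide), C1–C2 (CO), C6–C7 (diazoacetate), C13–C14 (aldol), C11=C12 (cross-metathesis) and C9–C10 (oxirane opening).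
- Forward: the chain is built linearly from (S)-2-methylglycidol; ring B and then ring A close in one operation (step 16); the C7/C8 oxirane is made in the last step but one.
- Stereochemistry: C8 comes from the chiral pool; C13 from a Ti–BINOL vinylogous aldol; C2 from a C2-symmetric chiral sulfonium ylide, its C–O bond never broken afterwards; C7 from a CBS reduction followed by inversion on oxirane closure. Z-C1=C15 comes from a chelated enolate, E-C11=C12 from metathesis, E-C3=C4 from the syn π-allyl.

Key step: step 16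

Assumption: the senses of induction of the (R)-BINOL/Ti(OiPr)4 catalyst (step 9, 13R) and of the (2R,5R)-thiolane ylide (step 15, 2S,3S oxirane) are taken from the accepted models for unsaturated aldehydes; should either prove opposite, the antipode of that reagent is used and nothing else changes.

**Route**

Step 1
Reactants: 1 (2S,5S)-hexane-2,5-diol
Product: 2 (2S,5S)-hexane-2,5-diyl dimethanesulfonate
Conditions: MsCl, Et3N, CH2Cl2, −20 → 0 °C
Reagents that add atoms: methanesulfonyl chloride, CS(=O)(=O)Cl
Why: Mesylation of both secondary alcohols (sulfene pathway) proceeds with retention and prepares a double displacement.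

Step 2
Reactants: 2 (2S,5S)-hexane-2,5-diyl dimethanesulfonate
Product: 3 (2R,5R)-2,5-dimethylthiolane
Conditions: Na2S·9H2O, DMSO, rt → 50 °C
Reagents that add atoms: sodium sulfide, [Na+].[Na+].[S-2]
Why: Twofold SN2 displacement by sulfide closes the thiolane with inversion at both carbons, which should give the C2-symmetric (2R,5R) sulfide.

Step 3
Reactants: 3 (2R,5R)-2,5-dimethylthiolane; 4 3-bromo-2-methylpropene
Product: 5 (2R,5R)-2,5-dimethyl-1-(2-methylprop-2-enyl)thiolanium tetrafluoroborate
Conditions: AgBF4, acetone, 0 °C → rt, dark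
Reagents that add atoms: silver tetrafluoroborate, [Ag+].F[B-](F)(F)F
Why: Silver-assisted S-alkylation of the sulfide by the allylic bromide gives a salt with a non-nucleophilic counter-ion; the C2 axis makes both sulfur lone pairs equivalent, so one salt is expected.

Step 4
Reactants: 6 methyl 2-methylacetoacetate
Product: 7 methyl 2-methyl-3-(trimethylsilyloxy)but-2-enoate
Conditions: Me3SiCl, Et3N, hexane, rt
Reagents that add atoms: chlorotrimethylsilane, C[Si](C)(C)Cl
Why: O-silylation of the β-keto ester enol (silyl enol ether formation) under amine base.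

Step 5
Reactants: 7 methyl 2-methyl-3-(trimethylsilyloxy)but-2-enoate
Product: 9 1-methoxy-2-methyl-1,3-bis(trimethylsilyloxy)buta-1,3-diene, via lithium dienolate 8 (not isolated)
Conditions: LiN(iPr)2, THF, −78 °C; then Me3SiCl, −78 °C → rt
Reagents that add atoms: chlorotrimethylsilane, C[Si](C)(C)Cl
Why: γ-Deprotonation of the silyl enol ether and O-silylation of the ester dienolate is the standard route to bis-silyl dienol ethers of acetoacetates.

Step 6
Reactants: 10 (S)-2-methylglycidol; 11 allylmagnesium chloride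
Product: 12 (R)-2-methylhex-5-ene-1,2-diol
Conditions: CuI (10 mol%), THF, −40 → 0 °C; aq. NH4Cl
Reagents that add atoms: none
Why: Copper-catalysed Grignard opening of the 2,2-disubstituted oxirane is an SN2 attack at the unsubstituted CH2, so the quaternary carbinol (future C8) is carried over untouched from the chiral pool.

Step 7
Reactants: 12 (R)-2-methylhex-5-ene-1,2-diol
Product: 13 (R)-2-methyl-1,2-bis(triethylsilyloxy)hex-5-ene
Conditions: Et3SiOTf, 2,6-lutidine, CH2Cl2, −78 → 0 °C
Reagents that add atoms: triethylsilyl trifluoromethanesulfonate, CC[Si](CC)(CC)OS(=O)(=O)C(F)(F)F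
Why: Silyl triflate silylation covers the tertiary alcohol as well; the tertiary ether later blocks tetronic acid formation from the γ-oxygenated β-keto ester and keeps the C7 reduction non-chelated.

Step 8
Reactants: 13 (R)-2-methyl-1,2-bis(triethylsilyloxy)hex-5-ene; 14 methacrolein
Product: 15 (2E,6R)-2,6-dimethyl-6,7-bis(triethylsilyloxy)hept-2-enal
Conditions: second-generation Hoveyda–Grubbs catalyst (5 mol%), excess 14, CH2Cl2, 40 °C
Reagents that add atoms: none
Why: Olefin cross-metathesis of a terminal alkene with methacrolein should give the trisubstituted enal as the thermodynamically favoured E isomer (C11=C12).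

Step 9
Reactants: 15 (2E,6R)-2,6-dimethyl-6,7-bis(triethylsilyloxy)hept-2-enal; 9 1-methoxy-2-methyl-1,3-bis(trimethylsilyloxy)buta-1,3-diene
Product: 17 methyl (5R,6E,10R)-5-hydroxy-2,6,10-trimethyl-3-oxo-10,11-bis(triethylsilyloxy)undec-6-enoate (C2 epimers), via silylated aldol adduct 16 (not isolated)
Conditions: Ti(OiPr)4 (10 mol%), (R)-BINOL (10 mol%), 4 Å sieves, THF, −78 °C → rt; then citric acid, MeOH, 0 °C
Reagents that add atoms: none
Why: Catalytic asymmetric vinylogous Mukaiyama aldol: the terminal carbon of the dienol ether adds 1,2 to the enal on the face selected by the titanium–BINOL complex, setting C13 (chain C5) as R; the mild methanolysis should remove only the trimethylsilyl groups.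

Step 10
Reactants: 17 methyl (5R,6E,10R)-5-hydroxy-2,6,10-trimethyl-3-oxo-10,11-bis(triethylsilyloxy)undec-6-enoate
Product: 18 methyl (5R,6E,10R)-5-(tert-butyldimethylsilyloxy)-2,6,10-trimethyl-3-oxo-10,11-bis(triethylsilyloxy)undec-6-enoate (C2 epimers)
Conditions: tBuMe2SiOTf, 2,6-lutidine, CH2Cl2, −78 °C
Reagents that add atoms: tert-butyldimethylsilyl trifluoromethanesulfonate, CC(C)(C)[Si](C)(C)OS(=O)(=O)C(F)(F)F
Why: Low-temperature silylation should outrun lactonization of the δ-hydroxy β-keto ester and shuts off retro-aldol and β-elimination in the next step.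

Step 11
Reactants: 18 methyl (5R,6E,10R)-5-(tert-butyldimethylsilyloxy)-2,6,10-trimethyl-3-oxo-10,11-bis(triethylsilyloxy)undec-6-enoate
Product: 20 methyl (2Z,5R,6E,10R)-5-(tert-butyldimethylsilyloxy)-2,6,10-trimethyl-10,11-bis(triethylsilyloxy)-3-(trifluoromethylsulfonyloxy)undeca-2,6-dienoate, via sodium enolate 19 (not isolated)
Conditions: NaH, Et2O, 0 °C; then Tf2O, −78 → 0 °C
Reagents that add atoms: trifluoromethanesulfonic anhydride, O=S(=O)(OS(=O)(=O)C(F)(F)F)C(F)(F)F
Why: O-triflation of the sodium-chelated β-keto ester enolate in a non-polar solvent should give the Z-enol triflate, with the oxygen substituent on C1 cis to C16; the C15 epimers converge here.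

Step 12
Reactants: 20 Z-enol triflate (name as in step 11)
Product: 22 methyl (2Z,5R,6E,10R)-5-(tert-butyldimethylsilyloxy)-2,6,10-trimethyl-11-oxo-10-(triethylsilyloxy)-3-(trifluoromethylsulfonyloxy)undeca-2,6-dienoate, via alkoxysulfonium chloride 21 (not isolated)
Conditions: (COCl)2, DMSO, CH2Cl2, −78 → −40 °C; then Et3N, −78 → 0 °C
Reagents that add atoms: none
Why: Swern conditions oxidize a primary triethylsilyl ether directly to the aldehyde (oxidative desilylation) and should leave the tertiary triethylsilyl ether, the secondary tert-butyldimethylsilyl ether and the enol triflate alone.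

Step 13
Reactants: 22 C7 aldehyde (name as in step 12); 23 ethyl diazoacetate
Product: 24 13-ethyl 1-methyl (2Z,5R,6E,10R)-5-(tert-butyldimethylsilyloxy)-2,6,10-trimethyl-11-oxo-10-(triethylsilyloxy)-3-(trifluoromethylsulfonyloxy)trideca-2,6-dienedioate
Conditions: SnCl2 (20 mol%), CH2Cl2, rt
Reagents that add atoms: none
Why: Roskamp homologation: Lewis-acid-promoted addition of the diazo ester to the aldehyde, then 1,2-hydride shift with loss of nitrogen, gives the β-keto ester (C6 pronucleophile) only after the other β-keto ester has been converted to its triflate.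

Step 14
Reactants: 24 β-keto ester enol triflate (name as in step 13)
Product: 25 13-ethyl 1-methyl (2Z,5R,6E,10R)-5-(tert-butyldimethylsilyloxy)-3-formyl-2,6,10-trimethyl-11-oxo-10-(triethylsilyloxy)trideca-2,6-dienedioate
Conditions: Pd(PPh3)4 (5 mol%), CO (1 atm), LiCl, Bu3SnH (slow addition), THF, 50 °C
Reagents that add atoms: carbon monoxide, [C-]#[O+]
Why: Palladium-catalysed carbonylative reduction (formylation) of the enol triflate: oxidative addition with retention of alkene geometry, CO insertion and hydride transfer to the acyl complex put the C2 aldehyde cis to C16.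

Step 15
Reactants: 25 Z-formyl enoate (name as in step 14); 5 (2R,5R)-2,5-dimethyl-1-(2-methylprop-2-enyl)thiolanium tetrafluoroborate
Product: 28 13-ethyl 1-methyl (2Z,5R,6E,10R)-5-(tert-butyldimethylsilyloxy)-2,6,10-trimethyl-11-oxo-3-[(2S,3S)-3-(prop-1-en-2-yl)oxiran-2-yl]-10-(triethylsilyloxy)trideca-2,6-dienedioate, via sulfonium ylide 26 (not isolated), via potassium enolate 27 (not isolated)
Conditions: 5, KN(SiMe3)2, THF, −78 °C; separately 25, KOtBu (1.0 equiv), THF, −78 °C; enolate solution added to ylide, −78 °C; AcOH quench at −78 °C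
Reagents that add atoms: none
Why: Asymmetric sulfur ylide epoxidation (Corey–Chaykovsky type) with a C2-symmetric thiolanium methallylide: the ylide face is set by the flanking methyl groups and the anti betaine closes to the trans oxirane faster than its alkoxide can acylate the cis ester, fixing C2 as S (C3 is lost later); the β-keto ester rides through as its potassium enolate, and the minor cis oxirane (C2 epimer) is removed by chromatography.

Step 16
Reactants: 28 open-chain vinyl oxirane (name as in step 15)
Product: 29 (2R,3E,8R,11E,13R)-13-(tert-butyldimethylsilyloxy)-6-(ethoxycarbonyl)-7-oxo-8-(triethylsilyloxy)cembra-1(15),3,11-trien-16,2-olide (C6 epimers)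
Conditions: Pd(PPh3)4 (10 mol%), dppe (10 mol%), THF, 65 °C, syringe-pump addition of 28 to a final 0.005 M
Reagents that add atoms: none
Why: Proposed new method: zerovalent palladium, bound to the isopropenyl group, ionizes the strained C3–O bond with inversion to give a syn 2-methyl-η3-allyl complex (C3–C4–C5) and the C2 alkoxide, which acylates the cis C16 methyl ester (5-exo-trig) to close butenolide ring B and expel methoxide; the methoxide takes the C6 proton of the β-keto ester and the soft enolate attacks the allyl terminus C5 anti to palladium, closing the 14-membered ring A with the new E-C3=C4 bond inside the ring and returning the catalyst. The closest known reaction is the neutral Tsuji–Trost macrocyclization of vinyl oxiranes tethered to β-keto ester or bis-sulfone pronucleophiles, in which the oxirane oxygen is the internal base; new here are the lactonization interposed between ionization and alkylation and the presence of a second allylic C–O bond. No lasting stereocenter is created: C2 keeps its configuration because its C–O bond is never broken, C3 becomes trigonal and the C6 epimers converge in step 17. The step needs ionization of C3–O rather than C2–O, which should follow from the accessible 1,1-disubstituted alkene on one side and the tetrasubstituted, electron-poor acrylate on the other, and distal (C5) rather than proximal (C3) attack, which the unsubstituted terminus and the larger ring favour. E geometry should follow from the syn allyl, in which the bulky C2 substituent points away from C5, and alkylation should outrun loss of the acidic C2–H because the β-keto ester is the strongest acid present and quenches the methoxide at once. If the alkoxide deprotonates C6 before it lactonizes, ring A forms first and the cis γ-hydroxy ester then lactonizes, so both orders lead to 29.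

Step 17
Reactants: 29 macrocyclic butenolide β-keto ester (name as in step 16)
Product: 30 (2R,3E,8R,11E,13R)-13-(tert-butyldimethylsilyloxy)-7-oxo-8-(triethylsilyloxy)cembra-1(15),3,11-trien-16,2-olide
Conditions: LiCl, H2O, DMSO, 130 °C
Reagents that add atoms: none
Why: Krapcho dealkoxycarbonylation removes the C6 ester under neutral conditions that silyl ethers tolerate and erases the C6 stereocenter.

Step 18
Reactants: 30 macrocyclic 7-ketone (name as in step 17)
Product: 31 (2R,3E,7R,8R,11E,13R)-13-(tert-butyldimethylsilyloxy)-7-hydroxy-8-(triethylsilyloxy)cembra-1(15),3,11-trien-16,2-olide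
Conditions: (S)-2-methyl-CBS-oxazaborolidine (0.5 equiv), catecholborane, toluene, −78 → −40 °C; MeOH quench
Reagents that add atoms: none
Why: Corey–Bakshi–Shibata reduction: with the quaternary silyloxy carbon C8 as the large group and C6H2 as the small one, the (S)-catalyst should deliver hydride to give 7R, the same sense as Felkin–Anh attack on the non-chelating α-silyloxy ketone (matched case).

Step 19
Reactants: 31 (7R)-alcohol (name as in step 18)
Product: 32 (2R,3E,7R,8R,11E,13R)-13-(tert-butyldimethylsilyloxy)-7-(methylsulfonyloxy)-8-(triethylsilyloxy)cembra-1(15),3,11-trien-16,2-olide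
Conditions: MsCl, Et3N, CH2Cl2, −20 °C
Reagents that add atoms: methanesulfonyl chloride, CS(=O)(=O)Cl
Why: Sulfonylation through sulfene converts the only free hydroxyl, a hindered secondary one, into a leaving group with retention.

Step 20
Reactants: 32 7-mesylate (name as in step 19)
Product: 33 (2R,3E,7S,8R,11E,13R)-7,8-epoxy-13-hydroxycembra-1(15),3,11-trien-16,2-olide
Conditions: Bu4NF·3H2O (3 equiv), THF, 0 °C → rt
Reagents that add atoms: none
Why: Fluoride desilylation frees the C8 alkoxide, which displaces the vicinal mesylate (3-exo-tet Williamson closure) with inversion at C7 to give the 7S,8R oxirane, and the same reagent uncovers the C13 hydroxyl.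

Step 21
Reactants: 33 13-hydroxy epoxide (name as in step 20)
Product: 34 (2R,3E,7S,8R,11E,13R)-13-acetoxy-7,8-epoxycembra-1(15),3,11-trien-16,2-olide (CNP0302675.1)
Conditions: Ac2O, pyridine, DMAP (cat.), CH2Cl2, 0 °C → rt
Reagents that add atoms: acetic anhydride, CC(=O)OC(C)=O
Why: DMAP-catalysed acylation of the secondary allylic alcohol; the oxirane and butenolide are inert to these conditions.

**Compound list**

1 | (2S,5S)-hexane-2,5-diol | C[C@H](O)CC[C@H](C)O | starting material
2 | (2S,5S)-hexane-2,5-diyl dimethanesulfonate | C[C@H](OS(C)(=O)=O)CC[C@H](C)OS(C)(=O)=O | intermediate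
3 | (2R,5R)-2,5-dimethylthiolane | C[C@@H]1CC[C@@H](C)S1 | intermediate
4 | 3-bromo-2-methylpropene | C=C(C)CBr | starting material
5 | (2R,5R)-2,5-dimethyl-1-(2-methylprop-2-enyl)thiolanium tetrafluoroborate | C[C@@H]1CC[C@@H](C)[S+]1CC(C)=C.F[B-](F)(F)F | intermediate
6 | methyl 2-methylacetoacetate | CC(=O)C(C)C(=O)OC | starting material
7 | methyl 2-methyl-3-(trimethylsilyloxy)but-2-enoate | COC(=O)C(C)=C(C)O[Si](C)(C)C | intermediate
8 | lithium 1-methoxy-2-methyl-3-(trimethylsilyloxy)buta-1,3-dien-1-olate | C=C(O[Si](C)(C)C)C(C)=C([O-])OC.[Li+] | intermediate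
9 | 1-methoxy-2-methyl-1,3-bis(trimethylsilyloxy)buta-1,3-diene | C=C(O[Si](C)(C)C)C(C)=C(OC)O[Si](C)(C)C | intermediate
10 | (S)-2-methylglycidol, (S)-(2-methyloxiran-2-yl)methanol | C[C@]1(CO)CO1 | starting material
11 | allylmagnesium chloride | C=CC[Mg]Cl | starting material
12 | (R)-2-methylhex-5-ene-1,2-diol | C=CCC[C@@](C)(O)CO | intermediate
13 | (R)-2-methyl-1,2-bis(triethylsilyloxy)hex-5-ene | C=CCC[C@@](C)(O[Si](CC)(CC)CC)CO[Si](CC)(CC)CC | intermediate
14 | methacrolein | C=C(C)C=O | starting material
15 | (2E,6R)-2,6-dimethyl-6,7-bis(triethylsilyloxy)hept-2-enal | O=C/C(C)=C/CC[C@@](C)(O[Si](CC)(CC)CC)CO[Si](CC)(CC)CC | intermediate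
16 | methyl (5R,6E,10R)-2,6,10-trimethyl-10,11-bis(triethylsilyloxy)-3,5-bis(trimethylsilyloxy)undeca-2,6-dienoate | COC(=O)C(C)=C(O[Si](C)(C)C)C[C@@H](O[Si](C)(C)C)/C(C)=C/CC[C@@](C)(O[Si](CC)(CC)CC)CO[Si](CC)(CC)CC | intermediate
17 | methyl (5R,6E,10R)-5-hydroxy-2,6,10-trimethyl-3-oxo-10,11-bis(triethylsilyloxy)undec-6-enoate (C2 epimers) | COC(=O)C(C)C(=O)C[C@@H](O)/C(C)=C/CC[C@@](C)(O[Si](CC)(CC)CC)CO[Si](CC)(CC)CC | intermediate
18 | methyl (5R,6E,10R)-5-(tert-butyldimethylsilyloxy)-2,6,10-trimethyl-3-oxo-10,11-bis(triethylsilyloxy)undec-6-enoate (C2 epimers) | COC(=O)C(C)C(=O)C[C@@H](O[Si](C)(C)C(C)(C)C)/C(C)=C/CC[C@@](C)(O[Si](CC)(CC)CC)CO[Si](CC)(CC)CC | intermediate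
19 | sodium Z-enolate of 18 | COC(=O)/C(C)=C(\[O-])C[C@@H](O[Si](C)(C)C(C)(C)C)/C(C)=C/CC[C@@](C)(O[Si](CC)(CC)CC)CO[Si](CC)(CC)CC.[Na+] | intermediate
20 | methyl (2Z,5R,6E,10R)-5-(tert-butyldimethylsilyloxy)-2,6,10-trimethyl-10,11-bis(triethylsilyloxy)-3-(trifluoromethylsulfonyloxy)undeca-2,6-dienoate | COC(=O)/C(C)=C(\OS(=O)(=O)C(F)(F)F)C[C@@H](O[Si](C)(C)C(C)(C)C)/C(C)=C/CC[C@@](C)(O[Si](CC)(CC)CC)CO[Si](CC)(CC)CC | intermediate
21 | dimethyl(alkoxy)sulfonium chloride of the primary oxygen of 20 | COC(=O)/C(C)=C(\OS(=O)(=O)C(F)(F)F)C[C@@H](O[Si](C)(C)C(C)(C)C)/C(C)=C/CC[C@@](C)(O[Si](CC)(CC)CC)CO[S+](C)C.[Cl-] | intermediate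
22 | methyl (2Z,5R,6E,10R)-5-(tert-butyldimethylsilyloxy)-2,6,10-trimethyl-11-oxo-10-(triethylsilyloxy)-3-(trifluoromethylsulfonyloxy)undeca-2,6-dienoate | COC(=O)/C(C)=C(\OS(=O)(=O)C(F)(F)F)C[C@@H](O[Si](C)(C)C(C)(C)C)/C(C)=C/CC[C@@](C)(O[Si](CC)(CC)CC)C=O | intermediate
23 | ethyl diazoacetate | CCOC(=O)C=[N+]=[N-] | starting material
24 | 13-ethyl 1-methyl (2Z,5R,6E,10R)-5-(tert-butyldimethylsilyloxy)-2,6,10-trimethyl-11-oxo-10-(triethylsilyloxy)-3-(trifluoromethylsulfonyloxy)trideca-2,6-dienedioate | COC(=O)/C(C)=C(\OS(=O)(=O)C(F)(F)F)C[C@@H](O[Si](C)(C)C(C)(C)C)/C(C)=C/CC[C@@](C)(O[Si](CC)(CC)CC)C(=O)CC(=O)OCC | intermediate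
25 | 13-ethyl 1-methyl (2Z,5R,6E,10R)-5-(tert-butyldimethylsilyloxy)-3-formyl-2,6,10-trimethyl-11-oxo-10-(triethylsilyloxy)trideca-2,6-dienedioate | COC(=O)/C(C)=C(\C=O)C[C@@H](O[Si](C)(C)C(C)(C)C)/C(C)=C/CC[C@@](C)(O[Si](CC)(CC)CC)C(=O)CC(=O)OCC | intermediate
26 | (2R,5R)-2,5-dimethylthiolanium 2-methylallylide | C[C@@H]1CC[C@@H](C)[S+]1[CH-]C(C)=C | intermediate
27 | potassium enolate of the β-keto ester of 25 | COC(=O)/C(C)=C(\C=O)C[C@@H](O[Si](C)(C)C(C)(C)C)/C(C)=C/CC[C@@](C)(O[Si](CC)(CC)CC)C([O-])=CC(=O)OCC.[K+] | intermediate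
28 | 13-ethyl 1-methyl (2Z,5R,6E,10R)-5-(tert-butyldimethylsilyloxy)-2,6,10-trimethyl-11-oxo-3-[(2S,3S)-3-(prop-1-en-2-yl)oxiran-2-yl]-10-(triethylsilyloxy)trideca-2,6-dienedioate | C=C(C)[C@@H]1O[C@H]1/C(=C(/C)C(=O)OC)C[C@@H](O[Si](C)(C)C(C)(C)C)/C(C)=C/CC[C@@](C)(O[Si](CC)(CC)CC)C(=O)CC(=O)OCC | intermediate
29 | (2R,3E,8R,11E,13R)-13-(tert-butyldimethylsilyloxy)-6-(ethoxycarbonyl)-7-oxo-8-(triethylsilyloxy)cembra-1(15),3,11-trien-16,2-olide (C6 epimers) | CC(C)(C)[Si](C)(C)O[C@@H]1CC2=C(C)C(=O)O[C@@H]2/C=C(\C)CC(C(=O)OCC)C(=O)[C@](C)(O[Si](CC)(CC)CC)CC/C=C/1C | intermediate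
30 | (2R,3E,8R,11E,13R)-13-(tert-butyldimethylsilyloxy)-7-oxo-8-(triethylsilyloxy)cembra-1(15),3,11-trien-16,2-olide | CC(C)(C)[Si](C)(C)O[C@@H]1CC2=C(C)C(=O)O[C@@H]2/C=C(\C)CCC(=O)[C@](C)(O[Si](CC)(CC)CC)CC/C=C/1C | intermediate
31 | (2R,3E,7R,8R,11E,13R)-13-(tert-butyldimethylsilyloxy)-7-hydroxy-8-(triethylsilyloxy)cembra-1(15),3,11-trien-16,2-olide | CC(C)(C)[Si](C)(C)O[C@@H]1CC2=C(C)C(=O)O[C@@H]2/C=C(\C)CC[C@@H](O)[C@](C)(O[Si](CC)(CC)CC)CC/C=C/1C | intermediate
32 | (2R,3E,7R,8R,11E,13R)-13-(tert-butyldimethylsilyloxy)-7-(methylsulfonyloxy)-8-(triethylsilyloxy)cembra-1(15),3,11-trien-16,2-olide | CC(C)(C)[Si](C)(C)O[C@@H]1CC2=C(C)C(=O)O[C@@H]2/C=C(\C)CC[C@@H](OS(C)(=O)=O)[C@](C)(O[Si](CC)(CC)CC)CC/C=C/1C | intermediate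
33 | (2R,3E,7S,8R,11E,13R)-7,8-epoxy-13-hydroxycembra-1(15),3,11-trien-16,2-olide | O[C@@H]1CC2=C(C)C(=O)O[C@@H]2/C=C(\C)CC[C@@H]2O[C@]2(C)CC/C=C/1C | intermediate
34 | (2R,3E,7S,8R,11E,13R)-13-acetoxy-7,8-epoxycembra-1(15),3,11-trien-16,2-olide (CNP0302675.1) | CC(=O)O[C@@H]1CC2=C(C)C(=O)O[C@@H]2/C=C(\C)CC[C@@H]2O[C@]2(C)CC/C=C/1C | target

**Step count and risks**

Total: 21 steps. Longest linear sequence: 16 steps (steps 6–21, from (S)-2-methylglycidol); steps 1–3 and 4–5 are side branches.

1. Step 16. After ionization the cationic allyl complex may lose the acidic C2–H to give a dienyl butenolide, intermolecular alkylation may outrun ring closure, or lactonization may lag so that no base is released. Fallback with known reactions, from 28 back to 29: palladium-catalysed 1,4-addition of acetic acid to the vinyl oxirane (Pd(PPh3)4, AcOH, THF, rt) should give the C5 acetate with a free C2 hydroxyl, which lactonizes on standing or on silica to the butenolide allylic acetate F1. A conventional intramolecular Tsuji–Trost alkylation of the β-keto ester (Pd(PPh3)4, dppe, N,O-bis(trimethylsilyl)acetamide, KOAc, THF, 65 °C, high dilution) then closes ring A to 29, so that ring B and ring A are formed in separate, individually precedented operations.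

2. Step 15. The ylide may be quenched by proton transfer from the β-keto ester, the enolate may be C-allylated by unreacted sulfonium salt on warming, and the trans selectivity on which C2 depends may erode. Fallback, from 24 back to 28: the β-keto ester is masked as its silyl enol ether (tBuMe2SiOTf, Et3N, CH2Cl2, −78 °C) to give the enol triflate bis-silyl compound F2. Formylation as in step 14 gives the aldehyde F3, and ylide epoxidation with a single equivalent of base gives the masked vinyl oxirane F4. Buffered fluoride (Bu4NF, AcOH, THF, −20 °C) then cleaves only the enol silane and delivers 28.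

3. Step 17. At 130 °C with chloride present the doubly allylic lactone may open or epimerize at C2, and silyl ethers may be lost. Fallback, from 29 back to 30: transesterification of the β-keto ester with allyl alcohol (DMAP cat., toluene, 100 °C, 4 Å sieves) gives the allyl β-keto ester F5. Palladium-catalysed deallylation with decarboxylation (Pd(OAc)2, PPh3, HCO2H, Et3N, THF, rt) then gives 30 at room temperature; the allyl ester should ionize far faster than the hindered allylic lactone.

**Further compounds**

F1 | step 16 | butenolide allylic acetate: 2R butenolide carrying the (E)-3-acetoxy-2-methylprop-1-enyl group on C2, chain still open between C5 and C6 | CC(=O)OC/C(C)=C/[C@H]1OC(=O)C(C)=C1C[C@@H](O[Si](C)(C)C(C)(C)C)/C(C)=C/CC[C@@](C)(O[Si](CC)(CC)CC)C(=O)CC(=O)OCC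
F2 | step 15 | tert-butyldimethylsilyl enol ether of the C6/C7 β-keto ester of 24 | COC(=O)/C(C)=C(\OS(=O)(=O)C(F)(F)F)C[C@@H](O[Si](C)(C)C(C)(C)C)/C(C)=C/CC[C@@](C)(O[Si](CC)(CC)CC)C(O[Si](C)(C)C(C)(C)C)=CC(=O)OCC
F3 | step 15 | Z-formyl enoate with the C6/C7 β-keto ester as tert-butyldimethylsilyl enol ether | COC(=O)/C(C)=C(\C=O)C[C@@H](O[Si](C)(C)C(C)(C)C)/C(C)=C/CC[C@@](C)(O[Si](CC)(CC)CC)C(O[Si](C)(C)C(C)(C)C)=CC(=O)OCC
F4 | step 15 | (2S,3S)-vinyl oxirane with the C6/C7 β-keto ester as tert-butyldimethylsilyl enol ether | C=C(C)[C@@H]1O[C@H]1/C(=C(/C)C(=O)OC)C[C@@H](O[Si](C)(C)C(C)(C)C)/C(C)=C/CC[C@@](C)(O[Si](CC)(CC)CC)C(O[Si](C)(C)C(C)(C)C)=CC(=O)OCC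
F5 | step 17 | allyl ester analogue of 29 (C6 epimers) | CC(C)(C)[Si](C)(C)O[C@@H]1CC2=C(C)C(=O)O[C@@H]2/C=C(\C)CC(C(=O)OCC=C)C(=O)[C@](C)(O[Si](CC)(CC)CC)CC/C=C/1C
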